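## The problem

The target is a cis-fused hydroazulene. Numbering used throughout: C1 is the methyl-bearing ring-fusion carbon, C2 the angelate carbon, C3 a methylene, C4 the isopropyl carbinol carbon, C5 the ring-fusion CH, C6 the aryl-ester carbon, C7 a methylene, C8 and C9 the methyl-substituted alkene, C10 a methylene; ring A is the cyclopentane C1–C5 and ring B the cycloheptene C1, C5–C10. Five stereocentres (1R,2S,4S,5R,6R) are crowded around the fusion bond: the C1 methyl, H5 and the isopropyl group lie on the convex face, the C2 and C4 oxygens on the concave face of ring A, and the C6 oxygen on the convex face of ring B, anti to the C4 hydroxyl. C1 dictates C5 through the ring fusion, the fused pair can dictate C4, and the C4 hydroxyl can hand a hydride to C6 on the correct face; at C2 it would deliver to the wrong face, so C2 needs an external reagent. Two different esters must be placed on the two secondary oxygens while the tertiary hydroxyl stays free. The angelate isomerises to the tiglate under base or nucleophilic catalysis, the tertiary hydroxyl is in an aldol relationship to C2 and C6 whenever these are carbonyls (retro-aldol, dehydration), and the C8=C9 alkene slips into conjugation at the C6 ketone stage. The enabling feature is that oxygen sits on C2 and C4 with C3 between them, while C1 and C5 are the β and α carbons of a C6 carbonyl and C8 mirrors C1 across that carbonyl, so a C2–C3–C4 unit that is nucleophilic at C2 and electrophilic at C4 can be annulated onto a symmetric dienone.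

## Retrosynthesis

**C2–O acyl bond.** The angelate is the most fragile group, so target 22 is cut last into alcohol 19 and angelic acid 20. Placing it earlier would expose the Z-enoate to every later base and hydride. The forward step must acylate a hindered secondary hydroxyl next to a quaternary carbon without Z to E isomerisation and without touching the tertiary hydroxyl.

**C2–H bond.** Alcohol 19 comes from ketone 18. The C4 hydroxyl sits on the face where the C2 oxygen has to end up, so hydroxyl-directed delivery would give the wrong epimer. A bulky external hydride from the convex face is required, and the C2 carbonyl must not exist while the directed reduction at C6 is run.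

**C2 carbonyl from nitro.** Ketone 18 is therefore traced to the secondary nitro compound 16 by a Nef reaction. Keeping C2 as nitro through all C6 operations means the two secondary oxygens are never free together, so no protecting group is needed to tell the esters apart. The forward step must be mild enough for an aryl ester, a trisubstituted alkene and a β-hydroxy ketone product.

**C6–O acyl bond.** Ester 16 is cut into diol 14 and 3,4,5-trimethoxybenzoyl chloride 15. Only the secondary C6 hydroxyl should react; the tertiary one is too hindered.

**C6–H bond.** Diol 14 comes from β,γ-unsaturated ketone 13 by intramolecular hydride delivery from the C4 hydroxyl. External hydride would attack from the convex face and give the wrong C6 epimer; directed delivery reaches the concave face and gives the anti diol.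

**Alkene position.** Ketone 13 is the deconjugated isomer of enone 11. The cut costs one step but is forced: the annulation needs the C7=C8 enone, the target the C8=C9 alkene. The forward step needs an extended dienolate protonated kinetically at C7, on a substrate that also carries an aldol hydroxyl and a nitro group.

**C1–C2 and C4–C5 (key).** Enone 11 is opened to dienone 7 and nitro ketone 9. Other ring A cuts (C2–C3 or C3–C4) would need a pre-formed quaternary C1 on a seven-membered ring. This one removes ring A and all of C1, C2, C4 and C5 as stereocentres at once and leaves two achiral pieces, one of them symmetric. The forward reaction must select one of two enantiotopic enone faces, form a quaternary centre with a primary nitronate and close the aldol with isopropyl on the convex face; the open-chain Michael adduct 10 is its intermediate.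

**Dienone 7.** A one-carbon ring expansion traces 7 through chloro ketone 6 to silyloxycyclopropane 5, silyl dienol ether 4 and 3,6-dimethylcyclohexenone 3, which comes from 3-methylcyclohex-2-en-1-one 1 by α′-methylation via enolate 2. A double condensation of a 1,4-diketone with an acetonedicarboxylate was weighed and set aside: 1,4-diketones close to cyclopentenones under base and ketone Knoevenagel condensations are unreliable. The ring expansion puts the former α-methyl carbon at the new β-position, as needed.

**Nitro ketone 9.** The C–N bond is cut to give 4-methylpent-1-en-3-one 8, with nitrogen brought in by conjugate addition at the nitro oxidation level. Adding a one-carbon nitroalkane to 8 would give a homologue with one carbon too many for a five-membered ring A.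

## Roads not taken

**Alternative 1:** Ring B is cut at C7–C8 and C1–C10. A rhodium vinylcarbenoid from methyl 2-diazobut-3-enoate A1 cyclopropanates the silyl enol ether alkene of tert-butyl (2E)-4-[(tert-butyldimethylsilyl)oxy]-2-methylpenta-2,4-dienoate A2. The cis-divinylcyclopropane then undergoes Cope rearrangement to cycloheptadiene A3.
- Merits: with a chiral catalyst such as dirhodium tetrakis[(S)-N-(4-dodecylbenzenesulfonyl)prolinate] this is one of the most dependable enantioselective routes to cycloheptadienes. It fixes the quaternary C1, and the C8=C9 alkene is born in the right place.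
- Weak points: A3 holds only ring B and one stereocentre. C8 carries an ester where a methyl is needed, a multi-step redox detour with a risk of allylic transposition. Ring A must still be built from the C1 ester by adding C3 and C4 and closing onto C5, which is the same aldol as in the chosen route, reached much later.
- Comparison: enantiocontrol at C1 and alkene placement are better precedented here. The chosen plan sets against this one operation that delivers ring A, four stereocentres and the full oxygen pattern from two achiral pieces, at the price of a less certain catalyst-controlled step and an alkene transposition.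

**Alternative 2:** The cut is C1–C5 and C1–C10. A carbenoid generated with dirhodium tetraacetate Rh2(OAc)4 from aryl diazoketone A4 adds to the ipso–ortho bond of the anisole ring and the norcaradiene opens to dihydroazulenone A5, closing both rings.
- Merits: the whole skeleton comes from a flat aromatic precursor in one step, and C4 is present beforehand to bias C1.
- Weak points: the carbenoid carbon bears a methyl group whose 1,2-hydride shift competes, and it must form a quaternary centre. The enantiopure tertiary benzylic carbinol of A4 has to be made first. A5 is at the wrong oxidation level: C5 is sp2, so the fusion hydrogen and cis fusion are still open, C6 is an enol ether, and two of three ring B double bonds must be removed while C8=C9 is created by a 1,4-reduction. Cycloheptatrienes also scramble by hydrogen shifts.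
- Comparison: this road is shorter to the carbon skeleton. The chosen plan sets against it that C1, C4 and C5 arrive as sp3 centres in the correct relative configuration and that only one alkene has to be moved.

**Alternative 3:** Ring B is cut at C1–C10. The silyl ketene acetal of vinyl ε-lactone A6 undergoes an Ireland–Claisen rearrangement through a boat transition state: C1 bonds to C10 as the C8–O bond breaks, giving cycloheptene acid A7.
- Merits: chirality is transferred stereospecifically from C8 to the quaternary C1 relative to C5 and C6. The C6 oxygen and the C8=C9 alkene are delivered in place, and no catalyst control is needed.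
- Weak points: A6 is a demanding target in itself, a medium-ring lactone with three stereocentres, a trans pair of vinyl groups and an ionisable tertiary allylic ester oxygen. A7 still lacks ring A: the vinyl carbons C3 and C4 carry neither the oxygen nor the isopropyl group, so the tertiary carbinol, the C2–C3 bond and the C2 stereocentre all remain.
- Comparison: this road is stronger in the certainty of stereochemical transmission and in setting C6 directly. The chosen plan sets against it a far shorter sequence and formation of ring A with its oxygen pattern in the same step that sets C1.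

Key step: step 6

## Route

Assumption: of the pseudoenantiomeric 9-amino-9-deoxy-epi-quinine and 9-amino-9-deoxy-epi-quinidine, the amine that delivers the (1R) series drawn is the one used.
Assumption: compounds 1, 8, 15 and 20 are taken to be commercially available.
Bicyclic intermediates are named with the azulene locants of the target (azulene C1, C3, C3a, C4, C6, C8a = route C2, C4, C5, C6, C8, C1).

Step 1
Reactants: 1 3-methylcyclohex-2-en-1-one
Product: 3 3,6-dimethylcyclohex-2-en-1-one (racemic), via lithium dienolate 2 (not isolated)
Conditions: LiN(i-Pr)2, THF, −78 °C; MeI, −78 → 0 °C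
Reagents that add atoms: iodomethane, CI
Why: Kinetic deprotonation takes the α′ proton and the cross-conjugated dienolate is C-methylated (enolate alkylation); the new centre is racemic and is removed in step 2.

Step 2
Reactants: 3 3,6-dimethylcyclohex-2-en-1-one
Product: 4 [(2,5-dimethylcyclohexa-1,5-dien-1-yl)oxy]trimethylsilane
Conditions: LiN(i-Pr)2, Me3SiCl, THF, −78 °C (in situ quench)
Reagents that add atoms: chlorotrimethylsilane, C[Si](C)(C)Cl
Why: A second kinetic α′-deprotonation removes the C6 methine proton and silylation traps the 2-silyloxy-1,3-diene (silyl enol ether formation); no stereocentre remains.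

Step 3
Reactants: 4 [(2,5-dimethylcyclohexa-1,5-dien-1-yl)oxy]trimethylsilane
Product: 5 [(3,6-dimethylbicyclo[4.1.0]hept-2-en-1-yl)oxy]trimethylsilane (racemic)
Conditions: Et2Zn, CH2I2, Et2O, 0 °C → rt
Reagents that add atoms: diiodomethane, ICI
Why: Furukawa-modified Simmons–Smith cyclopropanation; the electrophilic zinc carbenoid attacks the electron-rich enol ether alkene in preference to the other diene alkene, and the racemic stereocentres are destroyed in step 4.

Step 4
Reactants: 5 [(3,6-dimethylbicyclo[4.1.0]hept-2-en-1-yl)oxy]trimethylsilane
Product: 7 3,6-dimethylcyclohepta-2,6-dien-1-one, via chloro ketone 6 (not isolated)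
Conditions: FeCl3, DMF, 0 °C → rt; then NaOAc, MeOH, 65 °C
Reagents that add atoms: none
Why: FeCl3-mediated oxidative ring expansion of a silyloxycyclopropane: the alkoxy radical cleaves the internal cyclopropane bond, the tertiary radical is chlorinated and acetate removes HCl by E1cB elimination; the inserted CH2 becomes the α′ carbon and the former α-methyl carbon the β′ carbon of the symmetric dienone.

Step 5
Reactants: 8 4-methylpent-1-en-3-one
Product: 9 4-methyl-1-nitropentan-3-one
Conditions: NaNO2, AcOH, THF, rt
Reagents that add atoms: sodium nitrite, [Na+].[O-]N=O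
Why: Conjugate addition of nitrous acid to a vinyl ketone gives the β-nitro ketone; the mildly acidic medium prevents the reverse loss of HNO2, to which the product is prone under base.

Step 6
Reactants: 7 3,6-dimethylcyclohepta-2,6-dien-1-one; 9 4-methyl-1-nitropentan-3-one
Product: 11 (1S,3S,3aS,8aR)-3-hydroxy-6,8a-dimethyl-1-nitro-3-(propan-2-yl)-2,3,3a,7,8,8a-hexahydroazulen-4(1H)-one, via Michael adduct 10 (not isolated)
Conditions: 9-amino-9-deoxy-epi-quinine or 9-amino-9-deoxy-epi-quinidine (20 mol%, pseudoenantiomer giving the drawn configuration), 2-FC6H4CO2H (40 mol%), 9 (1.5 equiv), toluene, 9 kbar, 25 °C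
Reagents that add atoms: none
Why: The primary amine condenses with 7 to an iminium ion and the quinuclidine base delivers the nitronate carbon C2 of 9 to the β-carbon C1 of one enone arm, an iminium-catalysed nitro-Michael addition of the kind known for β,β-disubstituted cyclic enones under pressure. The resulting dienamine (or enol) attacks the pendant C4 ketone through C5 in a 5-(enolexo)-exo-trig aldol that closes ring A, and hydrolysis releases the catalyst; the closest known reaction type is the amine-catalysed nitro-Michael/intramolecular aldol domino annulation. C1 is set by the catalyst, and because the two iminium geometries of a symmetric ketone are the same species, the choice reduces to one facial decision on the arm syn to the catalyst side chain. C5 follows from C1, since the three-atom tether can reach C5 only on the face it occupies at C1, so the fusion is cis. C4 is set in the aldol: a hydrogen-bonded closed transition state keeps the carbonyl oxygen near C6, putting the hydroxyl on the concave face and isopropyl on the convex face, and the reversible aldol favours the same epimer through its O–H···O=C6 bond. C2 equilibrates through the nitronate to the epimer trans to isopropyl and is erased in step 10. The step needs mono-addition and no loss of HNO2 from 9: pressure favours the bond-forming events over fragmentation, the acid cocatalyst keeps free base low, and after the first addition the second enone is held as an unreactive dienamine until the intramolecular aldol consumes it.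

Step 7
Reactants: 11 (1S,3S,3aS,8aR)-3-hydroxy-6,8a-dimethyl-1-nitro-3-(propan-2-yl)-2,3,3a,7,8,8a-hexahydroazulen-4(1H)-one
Product: 13 (1S,3S,3aS,8aR)-3-hydroxy-6,8a-dimethyl-1-nitro-3-(propan-2-yl)-1,2,3,3a,8,8a-hexahydroazulen-4(5H)-one, via trilithium dienolate 12 (not isolated)
Conditions: LiN(i-Pr)2 (3.5 equiv), THF, −78 → −50 °C; AcOH, −78 °C
Reagents that add atoms: none
Why: Deconjugation by kinetic α-protonation of an extended dienolate: the first two equivalents of base form the C2 nitronate and the C4 lithium alkoxide (stable to retro-aldol at −78 °C and unable to eliminate), and the third removes a C9 γ-proton cis to the carbonyl because C5–H is flanked by two fully substituted carbons. Acetic acid protonates C7, moving the alkene to C8=C9, and returns the nitro group from the convex face.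

Step 8
Reactants: 13 (1S,3S,3aS,8aR)-3-hydroxy-6,8a-dimethyl-1-nitro-3-(propan-2-yl)-1,2,3,3a,8,8a-hexahydroazulen-4(5H)-one
Product: 14 (1S,3S,3aR,4R,8aR)-6,8a-dimethyl-1-nitro-3-(propan-2-yl)-1,2,3,3a,4,5,8,8a-octahydroazulene-3,4-diol
Conditions: Me4NBH(OAc)3, MeCN–AcOH (1:1), −30 °C
Reagents that add atoms: none
Why: Evans–Saksena anti reduction: the C4 hydroxyl exchanges onto boron and delivers hydride to the concave face of the C6 ketone, placing the new hydroxyl on the convex face (6R, anti to C4–OH). The reagent ignores ketones without a β-hydroxyl and the nitro group, and the medium is too weakly acidic at −30 °C to reconjugate the alkene.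

Step 9
Reactants: 14 (1S,3S,3aR,4R,8aR)-6,8a-dimethyl-1-nitro-3-(propan-2-yl)-1,2,3,3a,4,5,8,8a-octahydroazulene-3,4-diol; 15 3,4,5-trimethoxybenzoyl chloride
Product: 16 (1S,3S,3aR,4R,8aR)-3-hydroxy-6,8a-dimethyl-1-nitro-3-(propan-2-yl)-1,2,3,3a,4,5,8,8a-octahydroazulen-4-yl 3,4,5-trimethoxybenzoate
Conditions: pyridine, DMAP (cat.), CH2Cl2, 0 °C → rt
Reagents that add atoms: none
Why: DMAP-catalysed acylation; the secondary C6 hydroxyl on the convex face reacts, the hindered tertiary C4 hydroxyl does not, and pyridine is too weak a base to form the nitronate.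

Step 10
Reactants: 16 (1S,3S,3aR,4R,8aR)-3-hydroxy-6,8a-dimethyl-1-nitro-3-(propan-2-yl)-1,2,3,3a,4,5,8,8a-octahydroazulen-4-yl 3,4,5-trimethoxybenzoate
Product: 18 (3S,3aR,4R,8aR)-3-hydroxy-6,8a-dimethyl-1-oxo-3-(propan-2-yl)-1,2,3,3a,4,5,8,8a-octahydroazulen-4-yl 3,4,5-trimethoxybenzoate, via potassium nitronate 17 (not isolated)
Conditions: KOt-Bu, THF, 0 °C; then aq. TiCl3, NH4OAc, THF–H2O, 0 °C → rt
Reagents that add atoms: water, O
Why: Reductive Nef reaction: buffered TiCl3 reduces the nitronate through the oxime to the imine, which hydrolyses to the C2 ketone near pH 5–6, conditions that spare the alkene, the aryl ester and the new β-hydroxy ketone; the C2 configuration is erased on purpose.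

Step 11
Reactants: 18 (3S,3aR,4R,8aR)-3-hydroxy-6,8a-dimethyl-1-oxo-3-(propan-2-yl)-1,2,3,3a,4,5,8,8a-octahydroazulen-4-yl 3,4,5-trimethoxybenzoate
Product: 19 (1S,3S,3aR,4R,8aR)-1,3-dihydroxy-6,8a-dimethyl-3-(propan-2-yl)-1,2,3,3a,4,5,8,8a-octahydroazulen-4-yl 3,4,5-trimethoxybenzoate
Conditions: Li[HB(s-Bu)3], THF, −78 °C; H2O
Reagents that add atoms: none
Why: Bulky trialkylborohydride reduction of a cyclopentanone; hydride should enter from the convex face, anti to the pseudoaxial C1–C10 and C4–O bonds and away from ring B, giving the 2S alcohol cis to the C4 hydroxyl. The reagent carries a single hydride, so no hydroxyl-directed delivery to the wrong face is possible, and the aryl ester is inert at −78 °C.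

Step 12
Reactants: 19 (1S,3S,3aR,4R,8aR)-1,3-dihydroxy-6,8a-dimethyl-3-(propan-2-yl)-1,2,3,3a,4,5,8,8a-octahydroazulen-4-yl 3,4,5-trimethoxybenzoate; 20 angelic acid
Product: 22 (1S,3S,3aR,4R,8aR)-3-hydroxy-6,8a-dimethyl-3-(propan-2-yl)-4-[(3,4,5-trimethoxybenzoyl)oxy]-1,2,3,3a,4,5,8,8a-octahydroazulen-1-yl (2Z)-2-methylbut-2-enoate, via mixed anhydride 21 (not isolated)
Conditions: 2,4,6-Cl3C6H2COCl, Et3N, toluene, rt; then 19, 80 °C
Reagents that add atoms: none
Why: Yamaguchi-type esterification through the mixed anhydride without a nucleophilic catalyst, the standard way to make angelates without Z to E isomerisation; the secondary C2 hydroxyl reacts and the tertiary C4 hydroxyl does not.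

## Compound list

1 | 3-methylcyclohex-2-en-1-one | CC1=CC(=O)CCC1 | starting material
2 | lithium 5-methylcyclohexa-1,5-dien-1-olate | [Li+].[O-]C1=CCCC(C)=C1 | intermediate
3 | 3,6-dimethylcyclohex-2-en-1-one (racemic) | CC1CCC(C)=CC1=O | intermediate
4 | [(2,5-dimethylcyclohexa-1,5-dien-1-yl)oxy]trimethylsilane | CC1=C(O[Si](C)(C)C)C=C(C)CC1 | intermediate
5 | [(3,6-dimethylbicyclo[4.1.0]hept-2-en-1-yl)oxy]trimethylsilane (racemic) | C[Si](C)(C)OC12CC1(C)CCC(C)=C2 | intermediate
6 | 6-chloro-3,6-dimethylcyclohept-2-en-1-one (racemic) | CC1=CC(=O)CC(C)(Cl)CC1 | intermediate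
7 | 3,6-dimethylcyclohepta-2,6-dien-1-one | CC1=CC(=O)C=C(C)CC1 | intermediate
8 | 4-methylpent-1-en-3-one | CC(C)C(=O)C=C | starting material
9 | 4-methyl-1-nitropentan-3-one | CC(C)C(=O)CC[N+](=O)[O-] | intermediate
10 | (6R)-3,6-dimethyl-6-[(1S)-4-methyl-1-nitro-3-oxopentyl]cyclohept-2-en-1-one | CC(C)C(=O)C[C@H]([N+](=O)[O-])[C@@]1(C)CC(=O)C=C(C)CC1 | intermediate
11 | (1S,3S,3aS,8aR)-3-hydroxy-6,8a-dimethyl-1-nitro-3-(propan-2-yl)-2,3,3a,7,8,8a-hexahydroazulen-4(1H)-one (nitro carbon epimerisable, of no consequence) | [O-][N+](=O)[C@H]1C[C@](O)(C(C)C)[C@H]2C(=O)C=C(C)CC[C@@]12C | intermediate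
12 | trilithium salt of 11 (C2 nitronate, C4 alkoxide, C6–C9 dienolate) | [Li+].[Li+].[Li+].[O-][N+]([O-])=C1C[C@]([O-])(C(C)C)[C@H]2C([O-])=CC(C)=CC[C@@]12C | intermediate
13 | (1S,3S,3aS,8aR)-3-hydroxy-6,8a-dimethyl-1-nitro-3-(propan-2-yl)-1,2,3,3a,8,8a-hexahydroazulen-4(5H)-one | [O-][N+](=O)[C@H]1C[C@](O)(C(C)C)[C@H]2C(=O)CC(C)=CC[C@@]12C | intermediate
14 | (1S,3S,3aR,4R,8aR)-6,8a-dimethyl-1-nitro-3-(propan-2-yl)-1,2,3,3a,4,5,8,8a-octahydroazulene-3,4-diol (3a descriptor changes by priority only) | [O-][N+](=O)[C@H]1C[C@](O)(C(C)C)[C@H]2[C@H](O)CC(C)=CC[C@@]12C | intermediate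
15 | 3,4,5-trimethoxybenzoyl chloride | COc1cc(cc(OC)c1OC)C(Cl)=O | starting material
16 | (1S,3S,3aR,4R,8aR)-3-hydroxy-6,8a-dimethyl-1-nitro-3-(propan-2-yl)-1,2,3,3a,4,5,8,8a-octahydroazulen-4-yl 3,4,5-trimethoxybenzoate | [O-][N+](=O)[C@H]1C[C@](O)(C(C)C)[C@H]2[C@H](OC(=O)c3cc(OC)c(OC)c(OC)c3)CC(C)=CC[C@@]12C | intermediate
17 | potassium nitronate of 16 | [K+].[O-][N+]([O-])=C1C[C@](O)(C(C)C)[C@H]2[C@H](OC(=O)c3cc(OC)c(OC)c(OC)c3)CC(C)=CC[C@@]12C | intermediate
18 | (3S,3aR,4R,8aR)-3-hydroxy-6,8a-dimethyl-1-oxo-3-(propan-2-yl)-1,2,3,3a,4,5,8,8a-octahydroazulen-4-yl 3,4,5-trimethoxybenzoate | O=C1C[C@](O)(C(C)C)[C@H]2[C@H](OC(=O)c3cc(OC)c(OC)c(OC)c3)CC(C)=CC[C@@]12C | intermediate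
19 | (1S,3S,3aR,4R,8aR)-1,3-dihydroxy-6,8a-dimethyl-3-(propan-2-yl)-1,2,3,3a,4,5,8,8a-octahydroazulen-4-yl 3,4,5-trimethoxybenzoate | O[C@H]1C[C@](O)(C(C)C)[C@H]2[C@H](OC(=O)c3cc(OC)c(OC)c(OC)c3)CC(C)=CC[C@@]12C | intermediate
20 | angelic acid, (2Z)-2-methylbut-2-enoic acid | C/C=C(/C)C(=O)O | starting material
21 | (2Z)-2-methylbut-2-enoic 2,4,6-trichlorobenzoic anhydride | C/C=C(/C)C(=O)OC(=O)c1c(Cl)cc(Cl)cc1Cl | intermediate
22 | (1S,3S,3aR,4R,8aR)-3-hydroxy-6,8a-dimethyl-3-(propan-2-yl)-4-[(3,4,5-trimethoxybenzoyl)oxy]-1,2,3,3a,4,5,8,8a-octahydroazulen-1-yl (2Z)-2-methylbut-2-enoate | C/C=C(/C)C(=O)O[C@H]1C[C@](O)(C(C)C)[C@H]2[C@H](OC(=O)c3cc(OC)c(OC)c(OC)c3)CC(C)=CC[C@@]12C | target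

## Step count and least certain steps

Total: 12 steps. Longest linear sequence: 11 steps (1 to 22 through steps 1–4 and 6–12); the nitro ketone branch adds step 5.

**Step 6 (key step).** The most likely failures are:
- base-induced loss of nitrous acid from the β-nitro ketone before it adds, because the ketone acidifies the hydrogens next to the nitro-bearing carbon;
- a second, transannular conjugate addition of the still acidic C2 nitronate onto the remaining enone;
- incomplete discrimination between the enantiotopic enone faces at a congested β,β-disubstituted position.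

The fallback separates the two bond formations and masks the ketone. Setting out from 9, ketalisation (ethylene glycol, TsOH, toluene, water removal) gives 2-(2-nitroethyl)-2-(propan-2-yl)-1,3-dioxolane F1, which cannot lose HNO2. Its amine-catalysed addition to 7 under the same pressure conditions gives the ketal-protected adduct (6R)-3,6-dimethyl-6-{(1S)-1-nitro-2-[2-(propan-2-yl)-1,3-dioxolan-2-yl]ethyl}cyclohept-2-en-1-one F2. Aqueous acid then unveils 10, and pyrrolidinium acetate closes the aldol, returning to the route at 11.

**Step 7.** What may go wrong is deprotonation at the wrong site (C5 or the C8 methyl), retro-aldol opening of the alkoxide if the mixture warms, or reconjugation during work-up; all stem from a β-hydroxy enone being asked to carry three negative charges. The fallback avoids anionic intermediates. Setting out from 11, soft enolisation with Me3SiOTf and Et3N gives the tris(trimethylsilyl) derivative of 11 (C2 silyl nitronate, C4 silyl ether, C6–C9 silyl dienol ether) F3, formed as the more substituted endocyclic dienol ether. Bu4NF buffered with AcOH at −78 °C then removes all three silyl groups with kinetic protonation at C7, returning to the route at 13.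

**Step 11.** What may go wrong is poor facial selectivity: on the convex face the hydride passes the C1 methyl and the isopropyl group, so attack from the concave face may compete. The fallback inverts instead of selecting. Setting out from 18, Me4NBH(OAc)3 delivers hydride from the C4 hydroxyl and should give cleanly the epimeric alcohol (1R,3S,3aR,4R,8aR)-1,3-dihydroxy-6,8a-dimethyl-3-(propan-2-yl)-1,2,3,3a,4,5,8,8a-octahydroazulen-4-yl 3,4,5-trimethoxybenzoate F4. Mitsunobu inversion with chloroacetic acid, PPh3 and diisopropyl azodicarboxylate gives the (1S) chloroacetate (1S,3S,3aR,4R,8aR)-1-[(chloroacetyl)oxy]-3-hydroxy-6,8a-dimethyl-3-(propan-2-yl)-1,2,3,3a,4,5,8,8a-octahydroazulen-4-yl 3,4,5-trimethoxybenzoate F5; the same openness of the concave face that would spoil step 11 lets the carboxylate enter there. Thiourea with NaHCO3 in ethanol removes the chloroacetyl group without touching the aryl ester, returning to the route at 19.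

**Step 12.** What may go wrong is slow acylation of the hindered concave-face hydroxyl next to the quaternary carbon, so that prolonged heating isomerises the angeloyl unit to tigloyl. The fallback builds the Z-alkene on the ester instead of transferring it. Setting out from 19, acylation with 2-[bis(2,2,2-trifluoroethoxy)phosphoryl]propanoic acid (dicyclohexylcarbodiimide, DMAP, where no alkene geometry is at stake) gives the phosphonate ester (1S,3S,3aR,4R,8aR)-1-({2-[bis(2,2,2-trifluoroethoxy)phosphoryl]propanoyl}oxy)-3-hydroxy-6,8a-dimethyl-3-(propan-2-yl)-1,2,3,3a,4,5,8,8a-octahydroazulen-4-yl 3,4,5-trimethoxybenzoate F6. Still–Gennari olefination with acetaldehyde (KN(SiMe3)2, 18-crown-6, THF, −78 °C) then forms the Z-trisubstituted enoate directly, returning to the route at 22.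

## Further compounds

F1 | step 6 | 2-(2-nitroethyl)-2-(propan-2-yl)-1,3-dioxolane | CC(C)C1(CC[N+](=O)[O-])OCCO1
F2 | step 6 | (6R)-3,6-dimethyl-6-{(1S)-1-nitro-2-[2-(propan-2-yl)-1,3-dioxolan-2-yl]ethyl}cyclohept-2-en-1-one | CC(C)C1(C[C@H]([N+](=O)[O-])[C@@]2(C)CC(=O)C=C(C)CC2)OCCO1
F3 | step 7 | tris(trimethylsilyl) derivative of 11 (C2 silyl nitronate, C4 silyl ether, C6–C9 silyl dienol ether) | C[Si](C)(C)O[N+]([O-])=C1C[C@](O[Si](C)(C)C)(C(C)C)[C@H]2C(O[Si](C)(C)C)=CC(C)=CC[C@@]12C
F4 | step 11 | (1R,3S,3aR,4R,8aR)-1,3-dihydroxy-6,8a-dimethyl-3-(propan-2-yl)-1,2,3,3a,4,5,8,8a-octahydroazulen-4-yl 3,4,5-trimethoxybenzoate | O[C@@H]1C[C@](O)(C(C)C)[C@H]2[C@H](OC(=O)c3cc(OC)c(OC)c(OC)c3)CC(C)=CC[C@@]12C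
F5 | step 11 | (1S,3S,3aR,4R,8aR)-1-[(chloroacetyl)oxy]-3-hydroxy-6,8a-dimethyl-3-(propan-2-yl)-1,2,3,3a,4,5,8,8a-octahydroazulen-4-yl 3,4,5-trimethoxybenzoate | ClCC(=O)O[C@H]1C[C@](O)(C(C)C)[C@H]2[C@H](OC(=O)c3cc(OC)c(OC)c(OC)c3)CC(C)=CC[C@@]12C
F6 | step 12 | (1S,3S,3aR,4R,8aR)-1-({2-[bis(2,2,2-trifluoroethoxy)phosphoryl]propanoyl}oxy)-3-hydroxy-6,8a-dimethyl-3-(propan-2-yl)-1,2,3,3a,4,5,8,8a-octahydroazulen-4-yl 3,4,5-trimethoxybenzoate | CC(C(=O)O[C@H]1C[C@](O)(C(C)C)[C@H]2[C@H](OC(=O)c3cc(OC)c(OC)c(OC)c3)CC(C)=CC[C@@]12C)P(=O)(OCC(F)(F)F)OCC(F)(F)F
A1 | alternative 1 | methyl 2-diazobut-3-enoate | COC(=O)C(=[N+]=[N-])C=C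
A2 | alternative 1 | tert-butyl (2E)-4-[(tert-butyldimethylsilyl)oxy]-2-methylpenta-2,4-dienoate | C=C(O[Si](C)(C)C(C)(C)C)/C=C(\C)C(=O)OC(C)(C)C
A3 | alternative 1 | 1-tert-butyl 4-methyl (1R)-6-[(tert-butyldimethylsilyl)oxy]-1-methylcyclohepta-3,6-diene-1,4-dicarboxylate | COC(=O)C1=CC[C@@](C)(C(=O)OC(C)(C)C)C=C(O[Si](C)(C)C(C)(C)C)C1
A4 | alternative 2 | (5S)-2-diazo-5-(2-methoxy-4-methylphenyl)-6-methyl-5-[(triethylsilyl)oxy]heptan-3-one | CC(=[N+]=[N-])C(=O)C[C@](O[Si](CC)(CC)CC)(C(C)C)c1ccc(C)cc1OC
A5 | alternative 2 | (3S,8aR)-4-methoxy-6,8a-dimethyl-3-(propan-2-yl)-3-[(triethylsilyl)oxy]-2,3-dihydroazulen-1(8aH)-one | O=C1C[C@](O[Si](CC)(CC)CC)(C(C)C)C2=C(OC)C=C(C)C=C[C@@]12C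
A6 | alternative 3 | (4R,5R,7R)-5-[(tert-butyldimethylsilyl)oxy]-4,7-diethenyl-3,7-dimethyloxepan-2-one | C=C[C@@]1(C)C[C@@H](O[Si](C)(C)C(C)(C)C)[C@H](C=C)C(C)C(=O)O1
A7 | alternative 3 | (1R,6R,7R)-6-[(tert-butyldimethylsilyl)oxy]-7-ethenyl-1,4-dimethylcyclohept-3-ene-1-carboxylic acid | OC(=O)[C@]1(C)CC=C(C)C[C@@H](O[Si](C)(C)C(C)(C)C)[C@@H]1C=C
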